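## Analysis of the target

Target 30 is a 5,6-dihydro-2H-pyran-2-one (ring A: the ring oxygen and C1–C5; atoms are numbered from the lactone carbonyl C1 to the benzylic carbon C15). Its C5 carries one unbranched chain: the Z alkene C6=C7, methylene C8, the carbinols C9, C11 and C13 separated by the methylenes C10 and C12, and the phenethyl end C14–C15–phenyl. There are four stereocentres, C5 (S), C9 (R), C11 (S) and C13 (R). In a zigzag drawing the C9 and C11 hydroxyls are syn and the C11 and C13 hydroxyls are anti, while C5 is cut off from the triol by the alkene and C8. The sensitive groups are the unsaturated lactone (a Michael acceptor, base-labile, with an allylic C5–O bond), the Z alkene (isomerisation, over-reduction) and the free 1,3,5-triol, so the last deprotection has to be mild and acidic. The synthesis is hard because the triol carries only hydrogen on the carbons between the carbinols, which gives acyclic stereocontrol little to hold on to, because the two chain ends must be told apart, and because C5 can only be set by a reagent. The strategy rests on C7–C13: seven carbons with syn oxygens on C9 and C11 and methylenes at C8, C10 and C12. Joined C7 to C13 by a double bond they form a meso cis-dioxygenated cycloheptene (ring B), and with an oxygen bridge from C9 to C13 they form the 8-oxabicyclo[3.2.1]oct-6-ene that furan and a three-carbon oxyallyl unit give in one cycloaddition.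

## Retrosynthetic reasoning

**Lactone ring (C2=C3).** Target 30 comes from its tris-silyl ether 29 by acidic desilylation. Ring A of 29 is cut at C2=C3, a ring-closing metathesis of acrylate 28, which is the ester of dienol 27. Cutting here, and not at the C1–O bond, avoids a Z-selective enoate olefination and lets the C5 oxygen act as the tether for a six-membered closure.

**Z alkene (C6=C7).** Dienol 27 comes from enynol 26 by semihydrogenation. The alkyne is reduced before acylation and metathesis so that neither an acrylate nor a ruthenium carbene meets the triple bond. The alkyne also makes C6 a nucleophile for the chain extension.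

**C4–C5.** Enynol 26 is cut between C4 and C5, an allyl transfer from boron to ynal 25. The nearest stereocentre, C9, is four atoms from C5 and cannot direct it, so the forward step has to set C5 (S) by the reagent alone.

**C5–C6 and C6–C7.** Ynal 25 comes from terminal alkyne 23 by formylation, and 23 from aldehyde 22 by a one-carbon homologation. Aldehyde 22 comes from primary alcohol 21, which is released from the fully silylated 20, itself made from tetraol 19. These steps turn the C7 terminus into the alkyne and leave C9, C11 and C13 under one kind of protecting group.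

**C13 stereocentre and C13–C14.** Tetraol 19 comes from acetonide diol 18, and 18 from β-hydroxy ketone 17 by a hydroxyl-directed 1,3-anti reduction, so C13 is relayed from C11. Ketone 17 comes from PMB ether 16, the oxidation product of alcohol 15. Alcohol 15 is cut at C13–C14 into aldehyde 12 and the Grignard reagent 14 made from bromide 13. The C13–C14 bond is chosen because it lets the phenethyl group be bought.

**Telling the chain ends apart.** Aldehyde 12 comes from alcohol 11, the acetonide of triol 10. Only the free C9 hydroxyl of 10 has a 1,3-partner (the C7 hydroxyl), so the acetonide masks C7 and C9 and leaves the C13 hydroxyl as the only free one.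

**Ring B to chain (C7=C13).** Triol 10 comes from cycloheptenol 8 by cleavage of the C7=C13 double bond with reduction. This turns the ring, in which the cis relation of C9 and C11 is fixed, into the chain with its syn diol.

**Desymmetrisation.** Cycloheptenol 8 comes from the meso oxabicycle 6 by reductive cleavage of one bridging C–O bond under a chiral nickel catalyst. The forward step must deliver hydride to one of two enantiotopic alkene carbons. It then gives C9 and C11 in one absolute sense and leaves one oxygen free and the other as an ether.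

**The bicycle.** Ether 6 comes from the exo alcohol 5, 5 from ketone 4, and 4 through dibromide 3 from a [4+3] cycloaddition of furan 1 with the oxyallyl unit of tetrabromoacetone 2. Furan supplies C7, C8, C9, C13 and the bridging oxygen, and the ketone supplies C10–C12.

## Alternatives that were turned down

**Alternative 1:** Ring A is cut at C4–C5 and O–C1. The ynal A2 (C5 aldehyde on the C6≡C7 alkyne, triol already protected) and (E)-1-methoxybuta-1,3-diene A3 would combine in a hetero-Diels–Alder reaction. The catalyst is the chromium chloride complex (L)CrCl of trivalent chromium, where L is the doubly deprotonated Schiff base of 3-(1-adamantyl)-2-hydroxy-5-methylbenzaldehyde and cis-1-aminoindan-2-ol. The product is the 2,6-cis methoxy dihydropyran A1; acetal oxidation and semihydrogenation would follow.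
- For: the ring is formed with C5 set by the catalyst, independent of the remote centres, and in fewer steps than allylation, acylation and metathesis. On the C1–C5 portion this alternative is stronger than the chosen route.
- Against: it does nothing for C9, C11 and C13. The triol in A2 still needs its own stereocontrolled synthesis, and the acetal-to-lactone oxidation must spare an acid-labile acetonide and an alkyne.
- Comparison: the chosen route takes more steps at the lactone end, but it obtains two of the three triol centres and the distinction of the chain ends from one catalytic step on an achiral bicycle.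

**Alternative 2:** The chain is cut at C9–C10. The methyl ketone A5 (C10–C15, PMB ether at C13), enolised with a dialkylboron triflate, would add to the alkynyl aldehyde A6 (C6–C9). The product is the β-hydroxy ketone A4 with C9 set 1,5-anti to C13; a syn-selective reduction of the C11 ketone would complete the triad.
- For: it is convergent and short, and one stereocentre (C13) is relayed to both others. On step economy for C8–C15 it is stronger than the chosen route.
- Against: 1,5-induction depends on the ether at C13 and on the aldehyde, and A6 is small, unbranched and prone to isomerise to an allenyl aldehyde under amine and boron Lewis acid. C13 in A5 still needs an enantioselective step of its own.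
- Comparison: the chosen route is longer, but the syn C9/C11 relation is inherited from a ring, where it cannot be wrong, and C13 is set by a 1,3 relay, not a 1,5 relay.

**Alternative 3:** The C6=C7 bond is made by ring-closing metathesis. A C5 allylic alcohol and a C9 homoallylic alcohol would be joined through a diisopropylsilylene bridge in diene A8. The second-generation Grubbs catalyst (H2IMes)(PCy3)Cl2Ru=CHPh would close it to the eight-membered silaketal A7, in which only the Z alkene fits.
- For: the Z geometry is enforced by the ring, with no semihydrogenation and no risk of over-reduction. On this point it is stronger than the chosen route.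
- Against: the mixed silaketal needs two separate silylations without homodimer formation, and an eight-membered closure needs high dilution. Both halves need separate asymmetric syntheses (C5, and C9/C11/C13), and after the metathesis the lactone must still be built from the C3 ether by deprotection, oxidation, Z-olefination and lactonisation.
- Comparison: the chosen route accepts a Lindlar step but needs no separately made chiral fragment, and it reaches the lactone by a single closure.

Key step: step 5

Remark on the chemistry: (S)-BINAP is assumed to direct hydride to the alkene carbon beside the (S)-bridgehead of 6; if the opposite sense is found, (R)-BINAP is used and nothing else changes.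

## Route

Step 1
Reactants: 1 furan; 2 1,1,3,3-tetrabromoacetone
Product: 3 2,4-dibromo-8-oxabicyclo[3.2.1]oct-6-en-3-one (mixture of bromide epimers)
Conditions: Zn–Ag couple, furan (excess), THF, −10 °C to rt
Reagents that add atoms: none
Why: Zinc reduces 2 to a bromine-stabilised zinc oxyallyl cation, which adds across C2/C5 of furan in a [4+3] cycloaddition; the cis bridgeheads follow from the bridged ring, and the bromine configuration does not matter because both bromines are removed next.

Step 2
Reactants: 3 2,4-dibromo-8-oxabicyclo[3.2.1]oct-6-en-3-one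
Product: 4 8-oxabicyclo[3.2.1]oct-6-en-3-one (meso)
Conditions: Zn–Cu couple, NH4Cl, MeOH, −78 °C to rt
Reagents that add atoms: none
Why: Reductive dehalogenation of the α-bromo ketone through zinc enolates that NH4Cl protonates; the strained alkene and the ether bridge are not touched.

Step 3
Reactants: 4 8-oxabicyclo[3.2.1]oct-6-en-3-one
Product: 5 exo-8-oxabicyclo[3.2.1]oct-6-en-3-ol (meso; hydroxyl equatorial, on the same face of the seven-membered carbocycle as the oxygen bridge)
Conditions: SmI2, iPrOH, THF, reflux
Reagents that add atoms: none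
Why: Electron-transfer reduction by divalent samarium goes through a ketyl and a carbanion that is protonated to the more stable equatorial alcohol, whereas bulky hydrides would attack the exo face and give the axial alcohol; the product is meso, so only the relative configuration is at stake.

Step 4
Reactants: 5 exo-8-oxabicyclo[3.2.1]oct-6-en-3-ol
Product: 6 exo-3-[(4-methoxybenzyl)oxy]-8-oxabicyclo[3.2.1]oct-6-ene (meso)
Conditions: NaH, PMBCl, Bu4NI (cat.), THF/DMF, 0 °C to rt
Reagents that add atoms: 4-methoxybenzyl chloride, COc1ccc(CCl)cc1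
Why: Williamson ether synthesis; the PMB ether is chosen because it cannot migrate between oxygens and is later removed oxidatively without acid or base.

Step 5
Reactants: 6 exo-3-[(4-methoxybenzyl)oxy]-8-oxabicyclo[3.2.1]oct-6-ene
Product: 8 (1R,6S)-6-[(4-methoxybenzyl)oxy]cyclohept-3-en-1-ol, via diisobutylaluminium alkoxide 7 (not isolated)
Conditions: Ni(cod)2 (10 mol %), (S)-BINAP (15 mol %), iBu2AlH (1.2 equiv, syringe pump), THF, 60 °C; then aq. KNaC4H4O6
Reagents that add atoms: none
Why: The zerovalent nickel–BINAP complex binds the strained C=C of 6 on its exo face (the face of the oxygen bridge) and, with iBu2AlH, adds hydride and metal syn across it, hydride going to the alkene carbon next to the (S)-bridgehead (future C8) and the metal to the other (future C7). The β-alkoxy organometal so formed eliminates the bridging oxygen, helped by the Lewis-acidic aluminium, so that the C13–O bond breaks, the C7=C13 alkene appears and the oxygen stays on C9 as aluminium alkoxide 7, which aqueous tartrate hydrolyses to 8. The closest known reaction type is the nickel-catalysed enantioselective hydroalumination with ring opening of oxabenzonorbornadienes and 8-oxabicyclo[3.2.1]oct-6-enes. No ring is closed: the tetrahydropyran ring of the bicycle is opened and the seven-membered carbocycle (ring B) remains. No bond to C9 or C11 is made or broken; these centres become stereogenic in one sense (C9 R, C11 S in 8) because the chiral diphosphine on nickel chooses between the two enantiotopic alkene carbons, and they are cis because the ether in 6 is exo. The step needs selection between enantiotopic carbons, opening instead of plain reduction, and an inert product alkene: slow addition keeps free iBu2AlH low so that the uncatalysed, unselective hydroalumination cannot compete, ring strain and 60 °C drive the elimination, and the unstrained cycloheptene of 8 does not react further. The exo PMB ether lies far from the exo face of the alkene and, unlike a silyl ether, cannot migrate to the neighbouring alkoxide, so the distinction between the C9 and C11 oxygens is kept.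

Step 6
Reactants: 8 (1R,6S)-6-[(4-methoxybenzyl)oxy]cyclohept-3-en-1-ol
Product: 10 (3R,5S)-5-[(4-methoxybenzyl)oxy]heptane-1,3,7-triol, via secondary ozonide 9 (not isolated)
Conditions: O3, CH2Cl2, −78 °C (Sudan Red 7B end point); then NaBH4, MeOH, −78 °C to rt
Reagents that add atoms: ozone, [O-][O+]=O
Why: Ozonolysis with reductive work-up; the isolated alkene adds ozone much faster than the anisyl ring at −78 °C, and borohydride reduces whichever peroxidic form is present to the two primary alcohols at C7 and C13 without touching C9 or C11.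

Step 7
Reactants: 10 (3R,5S)-5-[(4-methoxybenzyl)oxy]heptane-1,3,7-triol
Product: 11 (3S)-4-[(4R)-2,2-dimethyl-1,3-dioxan-4-yl]-3-[(4-methoxybenzyl)oxy]butan-1-ol
Conditions: Me2C(OMe)2, PPTS (cat.), CH2Cl2, rt; then MeOH, rt (brief)
Reagents that add atoms: 2,2-dimethoxypropane, COC(C)(C)OC
Why: Acid-catalysed transketalisation; only the C7 and C9 hydroxyls stand 1,3 to each other, so only they can close a six-membered acetonide, and a mixed acyclic ketal at the C13 hydroxyl is cleaved again by the methanol treatment.

Step 8
Reactants: 11 (3S)-4-[(4R)-2,2-dimethyl-1,3-dioxan-4-yl]-3-[(4-methoxybenzyl)oxy]butan-1-ol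
Product: 12 (3R)-4-[(4R)-2,2-dimethyl-1,3-dioxan-4-yl]-3-[(4-methoxybenzyl)oxy]butanal
Conditions: Dess–Martin periodinane, NaHCO3, CH2Cl2, 0 °C to rt
Reagents that add atoms: none
Why: Dess–Martin oxidation under buffered, non-basic conditions, so that the β-alkoxy aldehyde does not eliminate and the acetonide stays (the descriptor at C11 changes only through the priority rules).

Step 9
Reactants: 12 (3R)-4-[(4R)-2,2-dimethyl-1,3-dioxan-4-yl]-3-[(4-methoxybenzyl)oxy]butanal; 13 (2-bromoethyl)benzene
Product: 15 (5S)-6-[(4R)-2,2-dimethyl-1,3-dioxan-4-yl]-5-[(4-methoxybenzyl)oxy]-1-phenylhexan-3-ol (both C13 epimers), via phenethylmagnesium bromide 14 (not isolated)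
Conditions: Mg, THF, rt; then 12, THF, −78 to 0 °C; aq. NH4Cl
Reagents that add atoms: none
Why: Grignard addition to the aldehyde forms the C13–C14 bond; the configuration at C13 is of no concern because the carbinol is oxidised in the next step.

Step 10
Reactants: 15 (5S)-6-[(4R)-2,2-dimethyl-1,3-dioxan-4-yl]-5-[(4-methoxybenzyl)oxy]-1-phenylhexan-3-ol
Product: 16 (5R)-6-[(4R)-2,2-dimethyl-1,3-dioxan-4-yl]-5-[(4-methoxybenzyl)oxy]-1-phenylhexan-3-one
Conditions: Dess–Martin periodinane, NaHCO3, CH2Cl2, rt
Reagents that add atoms: none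
Why: Dess–Martin oxidation of the secondary alcohol converges both epimers to one β-alkoxy ketone; the neutral conditions avoid elimination of the PMB ether.

Step 11
Reactants: 16 (5R)-6-[(4R)-2,2-dimethyl-1,3-dioxan-4-yl]-5-[(4-methoxybenzyl)oxy]-1-phenylhexan-3-one
Product: 17 (5R)-6-[(4R)-2,2-dimethyl-1,3-dioxan-4-yl]-5-hydroxy-1-phenylhexan-3-one
Conditions: DDQ, CH2Cl2/pH 7 phosphate buffer, 0 °C to rt
Reagents that add atoms: none
Why: Oxidative PMB cleavage: hydride abstraction from the electron-rich benzylic position gives an oxocarbenium ion that water hydrolyses; the buffer protects the acetonide and the β-hydroxy ketone from the acidic hydroquinone.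

Step 12
Reactants: 17 (5R)-6-[(4R)-2,2-dimethyl-1,3-dioxan-4-yl]-5-hydroxy-1-phenylhexan-3-one
Product: 18 (2S,4R)-1-[(4R)-2,2-dimethyl-1,3-dioxan-4-yl]-6-phenylhexane-2,4-diol
Conditions: Me4NBH(OAc)3, MeCN/AcOH, −30 °C
Reagents that add atoms: none
Why: Evans–Saksena reduction: the triacetoxyborohydride exchanges an acetate for the C11 hydroxyl and delivers hydride within the molecule through a chair-like six-membered transition state, which gives the 1,3-anti diol and so C13 (R); the acetonide tolerates acetic acid at this temperature.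

Step 13
Reactants: 18 (2S,4R)-1-[(4R)-2,2-dimethyl-1,3-dioxan-4-yl]-6-phenylhexane-2,4-diol
Product: 19 (3R,5S,7R)-9-phenylnonane-1,3,5,7-tetraol
Conditions: Dowex 50W (H+ form), MeOH, rt
Reagents that add atoms: none
Why: Acid-catalysed acetal exchange with methanol removes the acetonide; the resin is filtered off, so the polar tetraol needs no aqueous extraction.

Step 14
Reactants: 19 (3R,5S,7R)-9-phenylnonane-1,3,5,7-tetraol
Product: 20 (3R,5S,7R)-1,3,5,7-tetrakis[(tert-butyldimethylsilyl)oxy]-9-phenylnonane
Conditions: TBSOTf, 2,6-lutidine, CH2Cl2, −78 to 0 °C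
Reagents that add atoms: tert-butyldimethylsilyl trifluoromethanesulfonate, CC(C)(C)[Si](C)(C)OS(=O)(=O)C(F)(F)F
Why: Exhaustive silylation with the silyl triflate, which is reactive enough for the hindered secondary hydroxyls of a 1,3,5-array.

Step 15
Reactants: 20 (3R,5S,7R)-1,3,5,7-tetrakis[(tert-butyldimethylsilyl)oxy]-9-phenylnonane
Product: 21 (3R,5S,7R)-3,5,7-tris[(tert-butyldimethylsilyl)oxy]-9-phenylnonan-1-ol
Conditions: HF·pyridine, pyridine, THF, 0 °C
Reagents that add atoms: none
Why: Selective desilylation: the primary silyl ether is the least hindered and is cleaved first by buffered fluoride, while the three secondary ethers remain.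

Step 16
Reactants: 21 (3R,5S,7R)-3,5,7-tris[(tert-butyldimethylsilyl)oxy]-9-phenylnonan-1-ol
Product: 22 (3S,5S,7R)-3,5,7-tris[(tert-butyldimethylsilyl)oxy]-9-phenylnonanal
Conditions: Dess–Martin periodinane, NaHCO3, CH2Cl2, rt
Reagents that add atoms: none
Why: Dess–Martin oxidation to the β-silyloxy aldehyde without base (the descriptor at C9 changes only through the priority rules).

Step 17
Reactants: 22 (3S,5S,7R)-3,5,7-tris[(tert-butyldimethylsilyl)oxy]-9-phenylnonanal
Product: 23 (4R,6S,8R)-4,6,8-tris[(tert-butyldimethylsilyl)oxy]-10-phenyldec-1-yne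
Conditions: dimethyl (1-diazo-2-oxopropyl)phosphonate, K2CO3, MeOH, 0 °C to rt
Reagents that add atoms: dimethyl (1-diazo-2-oxopropyl)phosphonate, CC(=O)C(=[N+]=[N-])P(=O)(OC)OC
Why: Ohira–Bestmann (Seyferth–Gilbert) homologation: the diazophosphonate anion adds to the aldehyde, and loss of phosphate and nitrogen with a 1,2-hydrogen shift gives the terminal alkyne (C7≡C6); the mild carbonate conditions are tolerated by β-silyloxy aldehydes.

Step 18
Reactants: 23 (4R,6S,8R)-4,6,8-tris[(tert-butyldimethylsilyl)oxy]-10-phenyldec-1-yne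
Product: 25 (5R,7S,9R)-5,7,9-tris[(tert-butyldimethylsilyl)oxy]-11-phenylundec-2-ynal, via lithium acetylide 24 (not isolated)
Conditions: n-BuLi, THF, −78 °C; DMF, −78 to 0 °C; inverse quench into aq. KH2PO4
Reagents that add atoms: N,N-dimethylformamide, CN(C)C=O
Why: Formylation of a lithium acetylide: the hemiaminal alkoxide is stable until the buffered inverse quench, which releases the ynal (C5) and keeps dimethylamine from adding to it.

Step 19
Reactants: 25 (5R,7S,9R)-5,7,9-tris[(tert-butyldimethylsilyl)oxy]-11-phenylundec-2-ynal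
Product: 26 (4S,8R,10S,12R)-8,10,12-tris[(tert-butyldimethylsilyl)oxy]-14-phenyltetradec-1-en-5-yn-4-ol
Conditions: (−)-Ipc2BOMe, allylMgBr, Et2O, −78 °C to rt; then 25, −78 °C; then NaOH, H2O2, rt
Reagents that add atoms: allylmagnesium bromide, C=CC[Mg]Br
Why: Brown allylboration: B-allyldiisopinocampheylborane formed in the flask adds through a closed chair transition state with the alkynyl group equatorial, and the isopinocampheyl groups from (+)-α-pinene direct the allyl group to the Si face of the aldehyde, which corresponds to (S) at C5. C9, the nearest stereocentre, is four atoms away, so the reagent alone should decide.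

Step 20
Reactants: 26 (4S,8R,10S,12R)-8,10,12-tris[(tert-butyldimethylsilyl)oxy]-14-phenyltetradec-1-en-5-yn-4-ol
Product: 27 (4S,5Z,8R,10S,12R)-8,10,12-tris[(tert-butyldimethylsilyl)oxy]-14-phenyltetradeca-1,5-dien-4-ol
Conditions: H2 (1 atm), Pd/CaCO3 poisoned with Pb(OAc)2 (Lindlar catalyst), quinoline, EtOAc, rt, stopped after one equivalent
Reagents that add atoms: none
Why: Lindlar semihydrogenation: both hydrogens are delivered from the catalyst surface to the same face of the alkyne, which gives the Z alkene C6=C7; the alkyne binds to the poisoned palladium more strongly than the terminal alkene, which is therefore spared if the uptake is stopped in time.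

Step 21
Reactants: 27 (4S,5Z,8R,10S,12R)-8,10,12-tris[(tert-butyldimethylsilyl)oxy]-14-phenyltetradeca-1,5-dien-4-ol
Product: 28 (4S,5Z,8R,10S,12R)-8,10,12-tris[(tert-butyldimethylsilyl)oxy]-14-phenyltetradeca-1,5-dien-4-yl prop-2-enoate
Conditions: acryloyl chloride, iPr2NEt, CH2Cl2, −78 to 0 °C
Reagents that add atoms: acryloyl chloride, C=CC(=O)Cl
Why: O-Acylation of the only free hydroxyl; the low temperature and the hindered base keep the acrylate from polymerising or adding the amine.

Step 22
Reactants: 28 (4S,5Z,8R,10S,12R)-8,10,12-tris[(tert-butyldimethylsilyl)oxy]-14-phenyltetradeca-1,5-dien-4-yl prop-2-enoate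
Product: 29 (6S)-6-[(1Z,4R,6S,8R)-4,6,8-tris[(tert-butyldimethylsilyl)oxy]-10-phenyldec-1-en-1-yl]-5,6-dihydro-2H-pyran-2-one
Conditions: (PCy3)2Cl2Ru=CHPh (first-generation Grubbs catalyst, cat.), CH2Cl2 (high dilution), 40 °C
Reagents that add atoms: none
Why: Ring-closing metathesis: the ruthenium carbene starts at the terminal allyl alkene and closes onto the acrylate to form the six-membered lactone with loss of ethylene. The Z-disubstituted alkene is slower to react and could only close a four- or five-membered ring.

Step 23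
Reactants: 29 (6S)-6-[(1Z,4R,6S,8R)-4,6,8-tris[(tert-butyldimethylsilyl)oxy]-10-phenyldec-1-en-1-yl]-5,6-dihydro-2H-pyran-2-one
Product: 30 (6S)-6-[(1Z,4R,6S,8R)-4,6,8-trihydroxy-10-phenyldec-1-en-1-yl]-5,6-dihydro-2H-pyran-2-one
Conditions: HF (aq.), MeCN, 0 °C to rt
Reagents that add atoms: none
Why: Acidic fluoride desilylation of the three secondary silyl ethers; the lactone and the Z alkene tolerate these conditions, and the nearest free hydroxyl (C9) could reach the enoate only through an eight-membered ring, so no oxa-Michael addition is expected.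

## Compound list

1 | furan | c1ccoc1 | starting material
2 | 1,1,3,3-tetrabromoacetone | BrC(Br)C(=O)C(Br)Br | starting material
3 | 2,4-dibromo-8-oxabicyclo[3.2.1]oct-6-en-3-one (bromide epimers) | C1=C[C@@H]2C(Br)C(=O)C(Br)[C@H]1O2 | intermediate
4 | 8-oxabicyclo[3.2.1]oct-6-en-3-one | C1=C[C@@H]2CC(=O)C[C@H]1O2 | intermediate
5 | exo-8-oxabicyclo[3.2.1]oct-6-en-3-ol | C1=C[C@@H]2C[C@@H](O)C[C@H]1O2 | intermediate
6 | exo-3-[(4-methoxybenzyl)oxy]-8-oxabicyclo[3.2.1]oct-6-ene | C1=C[C@@H]2C[C@@H](OCc3ccc(OC)cc3)C[C@H]1O2 | intermediate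
7 | diisobutylaluminium (1R,6S)-6-[(4-methoxybenzyl)oxy]cyclohept-3-en-1-olate | CC(C)C[Al](CC(C)C)O[C@@H]1CC=CC[C@H](OCc2ccc(OC)cc2)C1 | intermediate
8 | (1R,6S)-6-[(4-methoxybenzyl)oxy]cyclohept-3-en-1-ol | O[C@@H]1CC=CC[C@H](OCc2ccc(OC)cc2)C1 | intermediate
9 | 5-[(4-methoxybenzyl)oxy]-8,9,10-trioxabicyclo[5.2.1]decan-3-ol (secondary ozonide of 8) | O[C@@H]1CC2OOC(O2)C[C@H](OCc3ccc(OC)cc3)C1 | intermediate
10 | (3R,5S)-5-[(4-methoxybenzyl)oxy]heptane-1,3,7-triol | OCC[C@@H](O)C[C@@H](OCc1ccc(OC)cc1)CCO | intermediate
11 | (3S)-4-[(4R)-2,2-dimethyl-1,3-dioxan-4-yl]-3-[(4-methoxybenzyl)oxy]butan-1-ol | CC1(C)OCC[C@H](C[C@@H](OCc2ccc(OC)cc2)CCO)O1 | intermediate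
12 | (3R)-4-[(4R)-2,2-dimethyl-1,3-dioxan-4-yl]-3-[(4-methoxybenzyl)oxy]butanal | CC1(C)OCC[C@H](C[C@@H](OCc2ccc(OC)cc2)CC=O)O1 | intermediate
13 | (2-bromoethyl)benzene | BrCCc1ccccc1 | starting material
14 | phenethylmagnesium bromide | Br[Mg]CCc1ccccc1 | intermediate
15 | (5S)-6-[(4R)-2,2-dimethyl-1,3-dioxan-4-yl]-5-[(4-methoxybenzyl)oxy]-1-phenylhexan-3-ol (C13 epimers) | CC1(C)OCC[C@H](C[C@@H](OCc2ccc(OC)cc2)CC(O)CCc2ccccc2)O1 | intermediate
16 | (5R)-6-[(4R)-2,2-dimethyl-1,3-dioxan-4-yl]-5-[(4-methoxybenzyl)oxy]-1-phenylhexan-3-one | CC1(C)OCC[C@H](C[C@@H](OCc2ccc(OC)cc2)CC(=O)CCc2ccccc2)O1 | intermediate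
17 | (5R)-6-[(4R)-2,2-dimethyl-1,3-dioxan-4-yl]-5-hydroxy-1-phenylhexan-3-one | CC1(C)OCC[C@H](C[C@@H](O)CC(=O)CCc2ccccc2)O1 | intermediate
18 | (2S,4R)-1-[(4R)-2,2-dimethyl-1,3-dioxan-4-yl]-6-phenylhexane-2,4-diol | CC1(C)OCC[C@H](C[C@@H](O)C[C@H](O)CCc2ccccc2)O1 | intermediate
19 | (3R,5S,7R)-9-phenylnonane-1,3,5,7-tetraol | OCC[C@@H](O)C[C@@H](O)C[C@H](O)CCc1ccccc1 | intermediate
20 | (3R,5S,7R)-1,3,5,7-tetrakis[(tert-butyldimethylsilyl)oxy]-9-phenylnonane | CC(C)(C)[Si](C)(C)OCC[C@@H](O[Si](C)(C)C(C)(C)C)C[C@@H](O[Si](C)(C)C(C)(C)C)C[C@H](O[Si](C)(C)C(C)(C)C)CCc1ccccc1 | intermediate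
21 | (3R,5S,7R)-3,5,7-tris[(tert-butyldimethylsilyl)oxy]-9-phenylnonan-1-ol | OCC[C@@H](O[Si](C)(C)C(C)(C)C)C[C@@H](O[Si](C)(C)C(C)(C)C)C[C@H](O[Si](C)(C)C(C)(C)C)CCc1ccccc1 | intermediate
22 | (3S,5S,7R)-3,5,7-tris[(tert-butyldimethylsilyl)oxy]-9-phenylnonanal | O=CC[C@@H](O[Si](C)(C)C(C)(C)C)C[C@@H](O[Si](C)(C)C(C)(C)C)C[C@H](O[Si](C)(C)C(C)(C)C)CCc1ccccc1 | intermediate
23 | (4R,6S,8R)-4,6,8-tris[(tert-butyldimethylsilyl)oxy]-10-phenyldec-1-yne | C#CC[C@@H](O[Si](C)(C)C(C)(C)C)C[C@@H](O[Si](C)(C)C(C)(C)C)C[C@H](O[Si](C)(C)C(C)(C)C)CCc1ccccc1 | intermediate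
24 | lithium acetylide of 23 | [Li]C#CC[C@@H](O[Si](C)(C)C(C)(C)C)C[C@@H](O[Si](C)(C)C(C)(C)C)C[C@H](O[Si](C)(C)C(C)(C)C)CCc1ccccc1 | intermediate
25 | (5R,7S,9R)-5,7,9-tris[(tert-butyldimethylsilyl)oxy]-11-phenylundec-2-ynal | O=CC#CC[C@@H](O[Si](C)(C)C(C)(C)C)C[C@@H](O[Si](C)(C)C(C)(C)C)C[C@H](O[Si](C)(C)C(C)(C)C)CCc1ccccc1 | intermediate
26 | (4S,8R,10S,12R)-8,10,12-tris[(tert-butyldimethylsilyl)oxy]-14-phenyltetradec-1-en-5-yn-4-ol | C=CC[C@H](O)C#CC[C@@H](O[Si](C)(C)C(C)(C)C)C[C@@H](O[Si](C)(C)C(C)(C)C)C[C@H](O[Si](C)(C)C(C)(C)C)CCc1ccccc1 | intermediate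
27 | (4S,5Z,8R,10S,12R)-8,10,12-tris[(tert-butyldimethylsilyl)oxy]-14-phenyltetradeca-1,5-dien-4-ol | C=CC[C@H](O)/C=C\C[C@@H](O[Si](C)(C)C(C)(C)C)C[C@@H](O[Si](C)(C)C(C)(C)C)C[C@H](O[Si](C)(C)C(C)(C)C)CCc1ccccc1 | intermediate
28 | (4S,5Z,8R,10S,12R)-8,10,12-tris[(tert-butyldimethylsilyl)oxy]-14-phenyltetradeca-1,5-dien-4-yl prop-2-enoate | C=CC[C@H](OC(=O)C=C)/C=C\C[C@@H](O[Si](C)(C)C(C)(C)C)C[C@@H](O[Si](C)(C)C(C)(C)C)C[C@H](O[Si](C)(C)C(C)(C)C)CCc1ccccc1 | intermediate
29 | (6S)-6-[(1Z,4R,6S,8R)-4,6,8-tris[(tert-butyldimethylsilyl)oxy]-10-phenyldec-1-en-1-yl]-5,6-dihydro-2H-pyran-2-one | O=C1C=CC[C@@H](/C=C\C[C@@H](O[Si](C)(C)C(C)(C)C)C[C@@H](O[Si](C)(C)C(C)(C)C)C[C@H](O[Si](C)(C)C(C)(C)C)CCc2ccccc2)O1 | intermediate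
30 | (6S)-6-[(1Z,4R,6S,8R)-4,6,8-trihydroxy-10-phenyldec-1-en-1-yl]-5,6-dihydro-2H-pyran-2-one | O=C1C=CC[C@@H](/C=C\C[C@@H](O)C[C@@H](O)C[C@H](O)CCc2ccccc2)O1 | target

## Step count and least certain steps

Total step count: 23. Longest linear sequence: 23 steps, from 1 and 2 to 30; bromide 13 enters as purchased in step 9.

**Step 5 (key step).** The enantiotopic alkene carbons may be told apart incompletely if uncatalysed hydroalumination by free iBu2AlH competes with the nickel-bound pathway, and hydrometalation may stop short of ring opening and end in plain reduction of the alkene. The fallback replaces steps 5 and 6; it sets out from 6 and comes back at 10. Asymmetric hydroboration of 6 with diisopinocampheylborane (the pinene enantiomer that places boron on the alkene carbon beside the (R)-bridgehead), followed by alkaline peroxide, should give 3-exo-[(4-methoxybenzyl)oxy]-8-oxabicyclo[3.2.1]octan-6-exo-ol F1. Swern oxidation gives 3-exo-[(4-methoxybenzyl)oxy]-8-oxabicyclo[3.2.1]octan-6-one F2. Baeyer–Villiger oxidation (mCPBA, NaHCO3), in which the oxygen-bearing bridgehead migrates, gives 7-[(4-methoxybenzyl)oxy]-2,9-dioxabicyclo[3.3.1]nonan-3-one F3. LiAlH4 reduces both the lactone carbonyl (future C7) and the masked aldehyde (future C13) of F3 and gives triol 10.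

**Step 3.** Protonation of the reduced ketone may not favour the equatorial alcohol enough, and any axial alcohol carried on would end as the anti C9/C11 diol. The fallback sets out from 4 and comes back at 5. LiBH(s-Bu)3 in THF at −78 °C attacks the exo face and gives endo-8-oxabicyclo[3.2.1]oct-6-en-3-ol F4. Mitsunobu inversion (4-nitrobenzoic acid, PPh3, diisopropyl azodicarboxylate) gives exo-8-oxabicyclo[3.2.1]oct-6-en-3-yl 4-nitrobenzoate F5, and K2CO3 in MeOH gives 5.

**Step 6.** Ozone may attack the electron-rich anisyl ring of the PMB ether once the alkene is consumed, which would degrade the protecting group. The fallback sets out from 8 and comes back at 10. Dihydroxylation with OsO4 (cat.) and N-methylmorpholine N-oxide gives 6-[(4-methoxybenzyl)oxy]cycloheptane-1,3,4-triol F6. NaIO4 cleaves its vicinal diol to (3S,5R)-3-hydroxy-5-[(4-methoxybenzyl)oxy]heptanedial F7, which is present largely as its lactol, and NaBH4 in the same flask reduces it to 10.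

**Step 19.** The slim alkynyl group may give poor facial discrimination in the allylboration, which would lower the purity at C5. The fallback sets out from 25 and comes back at 26. AllylMgBr without chiral control gives (8R,10S,12R)-8,10,12-tris[(tert-butyldimethylsilyl)oxy]-14-phenyltetradec-1-en-5-yn-4-ol as both C5 epimers F8. Dess–Martin oxidation gives the ynone (8R,10S,12R)-8,10,12-tris[(tert-butyldimethylsilyl)oxy]-14-phenyltetradec-1-en-5-yn-4-one F9. Midland reduction with (S)-Alpine-Borane (B-isopinocampheyl-9-borabicyclo[3.3.1]nonane from (−)-α-pinene), which contains no B–H bond and so spares the alkene, gives 26.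

**Step 22.** The ruthenium carbene may engage the Z alkene, which would scramble its geometry or close a five-membered ring with loss of the side chain. The fallback sets out from 26 and comes back at 29, so that no Z alkene is present during metathesis. Acylation of 26 with acryloyl chloride gives (4S,8R,10S,12R)-8,10,12-tris[(tert-butyldimethylsilyl)oxy]-14-phenyltetradec-1-en-5-yn-4-yl prop-2-enoate F10. Ring-closing metathesis with (PCy3)2Cl2Ru=CHPh gives (6S)-6-[(4R,6S,8R)-4,6,8-tris[(tert-butyldimethylsilyl)oxy]-10-phenyldec-1-yn-1-yl]-5,6-dihydro-2H-pyran-2-one F11; the internal alkyne could react with the carbene only by closing a four-membered ring. Lindlar semihydrogenation of F11 then gives 29.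

## Further compounds

F1 | step 5 | 3-exo-[(4-methoxybenzyl)oxy]-8-oxabicyclo[3.2.1]octan-6-exo-ol | O[C@H]1C[C@@H]2C[C@@H](OCc3ccc(OC)cc3)C[C@H]1O2
F2 | step 5 | 3-exo-[(4-methoxybenzyl)oxy]-8-oxabicyclo[3.2.1]octan-6-one | O=C1C[C@@H]2C[C@@H](OCc3ccc(OC)cc3)C[C@H]1O2
F3 | step 5 | 7-[(4-methoxybenzyl)oxy]-2,9-dioxabicyclo[3.3.1]nonan-3-one | O=C1C[C@@H]2C[C@@H](OCc3ccc(OC)cc3)C[C@H](O1)O2
F4 | step 3 | endo-8-oxabicyclo[3.2.1]oct-6-en-3-ol | C1=C[C@@H]2C[C@H](O)C[C@H]1O2
F5 | step 3 | exo-8-oxabicyclo[3.2.1]oct-6-en-3-yl 4-nitrobenzoate | C1=C[C@@H]2C[C@@H](OC(=O)c3ccc(cc3)[N+](=O)[O-])C[C@H]1O2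
F6 | step 6 | 6-[(4-methoxybenzyl)oxy]cycloheptane-1,3,4-triol (cis-3,4-diol, both faces) | O[C@@H]1CC(O)C(O)C[C@H](OCc2ccc(OC)cc2)C1
F7 | step 6 | (3S,5R)-3-hydroxy-5-[(4-methoxybenzyl)oxy]heptanedial | O=CC[C@@H](O)C[C@@H](OCc1ccc(OC)cc1)CC=O
F8 | step 19 | (8R,10S,12R)-8,10,12-tris[(tert-butyldimethylsilyl)oxy]-14-phenyltetradec-1-en-5-yn-4-ol (C5 epimers) | C=CCC(O)C#CC[C@@H](O[Si](C)(C)C(C)(C)C)C[C@@H](O[Si](C)(C)C(C)(C)C)C[C@H](O[Si](C)(C)C(C)(C)C)CCc1ccccc1
F9 | step 19 | (8R,10S,12R)-8,10,12-tris[(tert-butyldimethylsilyl)oxy]-14-phenyltetradec-1-en-5-yn-4-one | C=CCC(=O)C#CC[C@@H](O[Si](C)(C)C(C)(C)C)C[C@@H](O[Si](C)(C)C(C)(C)C)C[C@H](O[Si](C)(C)C(C)(C)C)CCc1ccccc1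
F10 | step 22 | (4S,8R,10S,12R)-8,10,12-tris[(tert-butyldimethylsilyl)oxy]-14-phenyltetradec-1-en-5-yn-4-yl prop-2-enoate | C=CC[C@H](OC(=O)C=C)C#CC[C@@H](O[Si](C)(C)C(C)(C)C)C[C@@H](O[Si](C)(C)C(C)(C)C)C[C@H](O[Si](C)(C)C(C)(C)C)CCc1ccccc1
F11 | step 22 | (6S)-6-[(4R,6S,8R)-4,6,8-tris[(tert-butyldimethylsilyl)oxy]-10-phenyldec-1-yn-1-yl]-5,6-dihydro-2H-pyran-2-one | O=C1C=CC[C@@H](C#CC[C@@H](O[Si](C)(C)C(C)(C)C)C[C@@H](O[Si](C)(C)C(C)(C)C)C[C@H](O[Si](C)(C)C(C)(C)C)CCc2ccccc2)O1
A1 | alternative 1 | 2,6-cis-2-methoxy-6-alkynyl-5,6-dihydro-2H-pyran with C9/C11 acetonide and C13 silyl ether | CO[C@H]1C=CC[C@@H](C#CC[C@@H]2C[C@@H](OC(C)(C)O2)C[C@H](O[Si](C)(C)C(C)(C)C)CCc2ccccc2)O1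
A2 | alternative 1 | C5–C15 ynal with C9/C11 acetonide and C13 silyl ether | O=CC#CC[C@@H]1C[C@@H](OC(C)(C)O1)C[C@H](O[Si](C)(C)C(C)(C)C)CCc1ccccc1
A3 | alternative 1 | (E)-1-methoxybuta-1,3-diene | CO/C=C/C=C
A4 | alternative 2 | 1,5-anti β-hydroxy ketone C6–C15 (C9 hydroxyl, C11 ketone, C13 PMB ether, triisopropylsilyl alkyne) | CC(C)[Si](C(C)C)(C(C)C)C#CC[C@@H](O)CC(=O)C[C@H](OCc1ccc(OC)cc1)CCc1ccccc1
A5 | alternative 2 | (4R)-4-[(4-methoxybenzyl)oxy]-6-phenylhexan-2-one | CC(=O)C[C@H](OCc1ccc(OC)cc1)CCc1ccccc1
A6 | alternative 2 | 4-(triisopropylsilyl)but-3-ynal | CC(C)[Si](C(C)C)(C(C)C)C#CCC=O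
A7 | alternative 3 | eight-membered diisopropylsilylene ketal with Z C6=C7 | COc1ccc(COCC[C@H]2/C=C\C[C@H](C[C@@H]3C[C@H](OC(C)(C)O3)CCc3ccccc3)O[Si](C(C)C)(C(C)C)O2)cc1
A8 | alternative 3 | acyclic diisopropylsilylene-bridged diene | COc1ccc(COCC[C@@H](C=C)O[Si](C(C)C)(C(C)C)O[C@H](CC=C)C[C@@H]2C[C@H](OC(C)(C)O2)CCc2ccccc2)cc1
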